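The route cuts the three C–O bonds from the styryl orthoester carbon (to O4, O6, O15), then C1–H (back to a C1 ketone), C6–O6 (back to C6–Si), C6–Si with C5–H (back to a C5=C6 alkene bearing O4–SiMe2H), C4–O4 with C15–O15 (back to a 4(15),5-diene), C4–C5 (ring A) and C10–C1 (aldol).
In the forward direction, ring B is the carvone ring and ring A closes by a samarium ketyl–alkyne cyclisation. The temporary oxasilolane closes in the key step and is then oxidised away. The dioxane (O4/O6) and dioxolane (O4/O15) rings of the orthoester cage close together in the penultimate step.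
The enabling feature is that O4 sits on C4 of ring A, allylic to C5=C6 of ring B at the ring junction. O4, H5 and O6 share one face, and O4 and O6 are 1,3-related through C5. A silicon atom on O4 therefore reaches C6 through the five-membered ring O4–Si–C6–C5–C4 and passes its hydrogen to C5.
C7 comes from (R)-carvone, C10 from an axial aldol addition cis to the isopropyl group, and C4 from osmylation anti to C14. C5 and C6 come from the tethered syn hydrosilylation, with C6–O formed with retention. The cage fixes the orthoester carbon. C1 is set last, by axial hydride addition to a C1 ketone that is carried through unprotected.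

Key step: step 10

Assumption: eudesmane numbering is used; α is the face of the bicycle that carries C14 and β the opposite face; every bicyclic compound has 10α-methyl and 7β-isopropyl. The carbinol centres C1 (in 6, 7) and C5 (in 7, 8) are drawn as the expected isomers, and both are erased before the key step.

Step 1
Reactants: 1 (R)-(−)-carvone
Product: 2 (R)-carvotanacetone, (5R)-2-methyl-5-(propan-2-yl)cyclohex-2-en-1-one
Conditions: H2 (1 atm), RhCl(PPh3)3 (cat.), benzene, rt
Reagents that add atoms: none
Why: Homogeneous hydrogenation with RhCl(PPh3)3 saturates the unhindered 1,1-disubstituted isopropenyl alkene and leaves the trisubstituted conjugated enone alone, so the C7 stereocentre of the chiral pool is carried over unchanged.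

Step 2
Reactants: 3 pent-4-yn-1-ol
Product: 4 pent-4-ynal
Conditions: Dess–Martin periodinane, CH2Cl2, 0 °C to rt
Reagents that add atoms: none
Why: Dess–Martin oxidation takes the primary alcohol to the aldehyde without over-oxidation and without touching the terminal alkyne.

Step 3
Reactants: 2 (R)-carvotanacetone; 4 pent-4-ynal
Product: 6 (2R,5R)-2-[(1R)-1-hydroxypent-4-yn-1-yl]-2-methyl-5-(propan-2-yl)cyclohexan-1-one, via lithium enolate 5 (not isolated)
Conditions: LiBH(s-Bu)3, THF, −78 °C; then 4, −78 °C; AcOH quench
Reagents that add atoms: none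
Why: Reductive aldol reaction: 1,4-hydride addition to the β-unsubstituted enone gives only the C5=C10 enolate 5, which adds to the aldehyde axially through a chair-like ring B with equatorial isopropyl group, so that the new C10–C1 bond is cis and C14 trans to the isopropyl group, while the closed Zimmerman–Traxler chair should favour the 1R carbinol drawn, a centre that is erased in step 5.

Step 4
Reactants: 6 alkynyl β-hydroxy ketone
Product: 7 eudesm-4(15)-ene-1β,5α-diol (cis-fused decalin, exocyclic C4=C15H2)
Conditions: SmI2, HMPA, t-BuOH, THF, 0 °C to rt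
Reagents that add atoms: none
Why: Samarium ketyl–alkyne reductive cyclisation: electron transfer to the C5 ketone, helped by chelation of samarium to O1, gives a ketyl that adds 6-exo-dig to C4 (closure favoured by the quaternary C10), and the vinyl radical is reduced and protonated to the exocyclic C4=C15 methylene; the C5 carbinol, expected cis-fused from the chair with axial side chain, is erased in step 6.

Step 5
Reactants: 7 eudesm-4(15)-ene-1β,5α-diol
Product: 8 5α-hydroxyeudesm-4(15)-en-1-one
Conditions: Dess–Martin periodinane, CH2Cl2, 0 °C to rt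
Reagents that add atoms: none
Why: Dess–Martin oxidation acts only on the secondary C1 carbinol, converges both C1 epimers on one ketone and, being non-basic, avoids retro-aldol opening of the β-hydroxy ketone.

Step 6
Reactants: 8 5α-hydroxyeudesm-4(15)-en-1-one
Product: 9 eudesma-4(15),5-dien-1-one
Conditions: Ph2S[OC(CF3)2Ph]2, CH2Cl2, 0 °C to rt
Reagents that add atoms: none
Why: Sulfurane dehydration of a tertiary alcohol: the activated allylic C5–O bond can lose a proton only from C6 because C4 and C10 carry no hydrogen, and the acid-free medium keeps the exocyclic C4=C15 bond from moving into ring A.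

Step 7
Reactants: 9 eudesma-4(15),5-dien-1-one
Product: 10 4β,15-dihydroxyeudesm-5-en-1-one (C15 axial on the α face)
Conditions: OsO4 (cat.), NMO, acetone/H2O, 0 °C to rt
Reagents that add atoms: OsO4, O=[Os](=O)(=O)=O; N-methylmorpholine N-oxide, C[N+]1([O-])CCOCC1; water, O
Why: Upjohn dihydroxylation: the exposed 1,1-disubstituted C4=C15 bond is osmylated far faster than the trisubstituted C5=C6 bond, which is wedged between quaternary C10 and the isopropyl-bearing C7 as in the notoriously inert 5-enes of steroids, and osmium comes in anti to the axial C14 (1,3 to C4), which places O4 on the β face and C15 axial on the α face.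

Step 8
Reactants: 10 4β,15-dihydroxyeudesm-5-en-1-one
Product: 11 15-(tert-butyldimethylsilyloxy)-4β-hydroxyeudesm-5-en-1-one
Conditions: TBSCl, imidazole, CH2Cl2, 0 °C to rt
Reagents that add atoms: tert-butyldimethylsilyl chloride, CC(C)(C)[Si](C)(C)Cl
Why: Silylation distinguishes the primary O15 from the tertiary O4 on steric grounds.

Step 9
Reactants: 11 15-(tert-butyldimethylsilyloxy)-4β-hydroxyeudesm-5-en-1-one
Product: 12 15-(tert-butyldimethylsilyloxy)-4β-(dimethylsilyloxy)eudesm-5-en-1-one
Conditions: Me2SiHCl, imidazole, DMAP (cat.), CH2Cl2, 0 °C to rt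
Reagents that add atoms: chlorodimethylsilane, C[SiH](C)Cl
Why: The small, electrophilic chlorosilane silylates even the hindered tertiary allylic alcohol, and imidazole does not enolise the C1 ketone.

Step 10
Reactants: 12 15-(tert-butyldimethylsilyloxy)-4β-(dimethylsilyloxy)eudesm-5-en-1-one
Product: 13 15-(tert-butyldimethylsilyloxy)-4β,6β-[oxy(dimethylsilanediyl)]-5βH-eudesman-1-one (trans-decalin; oxasilolane O4–Si–C6–C5–C4)
Conditions: Pt2[(CH2=CHSiMe2)2O]3 (2 mol %), toluene, 60 °C
Reagents that add atoms: none
Why: Oxidative addition of the Si–H bond to zerovalent platinum, binding of C5=C6, syn migratory insertion that puts hydrogen on C5 and platinum on C6 (six-membered platinacycle Pt–Si–O4–C4–C5–C6) and C6–Si reductive elimination with retention make up a Chalk–Harrod cycle. The closest known reaction type is the platinum-catalysed intramolecular hydrosilylation of allylic (hydrido)silyl ethers, the first half of the hydrosilylation–oxidation route from allylic alcohols to 1,3-diols. The one ring that closes, the oxasilolane O4–Si–C6–C5–C4, forms in the 5-endo-trig mode, because the 4-exo alternative would need an oxasiletane and a platinum–carbon bond at the fully substituted C5; this fixes silicon on C6 and hydrogen on C5. C5 and C6 are set in one suprafacial event, and the face is dictated by the C4 stereocentre: the C4–O4 bond lies close to the alkene plane and leans to the β side, while the α side of C5 is a cleft between the axial C14 and the axial C15H2OTBS group, so the three-atom O4–Si–Pt arm can fold only over the β face. The result is H5 β (trans-decalin) and an equatorial C6–Si bond cis to the isopropyl group, with the new ring spanning the two peri-equatorial positions as a C5 envelope, trans-fused to ring A and to ring B and relaxed by the long Si–C and Si–O bonds. The step needs face selectivity against the pseudoaxial β isopropyl group at C7 and chemoselectivity for the alkene over the C1 ketone; intramolecular delivery and the geminal substitution at C4 secure the first, and the poor carbonyl affinity of platinum silyl hydrides secures the second.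

Step 11
Reactants: 13 oxasilolane
Product: 14 15-(tert-butyldimethylsilyloxy)-4β,6β-dihydroxy-5βH-eudesman-1-one
Conditions: 30% H2O2, KF, KHCO3, THF/MeOH, rt to 40 °C
Reagents that add atoms: hydrogen peroxide, OO
Why: Tamao–Fleming oxidation: fluoride and hydroperoxide add to the strained alkoxysilane, C6 migrates from silicon to oxygen with retention to give the equatorial 6β-hydroxyl, and hydrolysis frees O4, while the hindered C1 ketone and the TBS ether tolerate the buffered peroxide.

Step 12
Reactants: 14 15-(tert-butyldimethylsilyloxy)-4β,6β-dihydroxy-5βH-eudesman-1-one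
Product: 15 4β,6β,15-trihydroxy-5βH-eudesman-1-one
Conditions: Bu4NF, THF, rt
Reagents that add atoms: none
Why: Fluoride-induced desilylation frees O15; no centre next to the ketone can epimerise because C10 is quaternary, and no β-hydroxy ketone is present that could undergo retro-aldol cleavage.

Step 13
Reactants: 16 (E)-cinnamonitrile
Product: 18 trimethyl (E)-orthocinnamate, via methyl (E)-cinnamimidate hydrochloride 17 (not isolated)
Conditions: HCl (g), MeOH (1.1 equiv), Et2O, 0 °C; solvent removed; MeOH (excess), hexane, rt
Reagents that add atoms: methanol, CO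
Why: Pinner reaction: HCl-promoted addition of methanol to the nitrile gives the imidate salt 17, whose methanolysis replaces nitrogen by two further methoxy groups with precipitation of NH4Cl, the conjugated E alkene taking no part.

Step 14
Reactants: 15 4β,6β,15-trihydroxy-5βH-eudesman-1-one; 18 trimethyl (E)-orthocinnamate
Product: 19 1-oxo orthoester, the (E)-styryl orthoester bridging O4, O6 and O15 of 15
Conditions: 18 (1.1 equiv), PPTS (cat.), 4 Å molecular sieves, CH2Cl2, rt; Et3N quench
Reagents that add atoms: none
Why: Acid-catalysed transorthoesterification: stepwise exchange of the three methoxy groups through dioxocarbenium ions closes the dioxane across the peri-equatorial O4 and O6 and the dioxolane across O4 and the axial C15–O15 (a 2,7,8-trioxabicyclo[3.2.1]octane), loss of three molecules of methanol drives it, the cage allows only one configuration at the new orthoester carbon, and the C1 ketone leaves no fourth hydroxyl to compete.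

Step 15
Reactants: 19 1-oxo orthoester
Product: 20 CNP0190302.1, (1S,4S,5R,6R,7S,10S)-5βH-eudesmane-1α,4β,6β,15-tetraol 4,6,15-[(E)-orthocinnamate], orthoester carbon S
Conditions: NaBH4, MeOH, 0 °C
Reagents that add atoms: none
Why: Hydride reduction of a 10-methyl-1-decalone: borohydride attacks axially from the β face, away from the neighbouring axial C14, and gives the equatorial 1α alcohol, while the orthoester and the styryl alkene, which is not conjugated to a carbonyl group, are inert to NaBH4.

Compound list
1 | (R)-(−)-carvone | CC(=C)[C@@H]1CC=C(C)C(=O)C1 | starting material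
2 | (R)-carvotanacetone | CC(C)[C@@H]1CC=C(C)C(=O)C1 | intermediate
3 | pent-4-yn-1-ol | C#CCCCO | starting material
4 | pent-4-ynal | C#CCCC=O | intermediate
5 | lithium (5R)-2-methyl-5-(propan-2-yl)cyclohex-1-en-1-olate | CC(C)[C@@H]1CCC(C)=C([O-])C1.[Li+] | intermediate
6 | (2R,5R)-2-[(1R)-1-hydroxypent-4-yn-1-yl]-2-methyl-5-(propan-2-yl)cyclohexan-1-one | CC(C)[C@@H]1CC[C@](C)([C@H](O)CCC#C)C(=O)C1 | intermediate
7 | eudesm-4(15)-ene-1β,5α-diol (cis-decalin) | CC(C)[C@@H]1CC[C@]2(C)[C@H](O)CCC(=C)[C@]2(O)C1 | intermediate
8 | 5α-hydroxyeudesm-4(15)-en-1-one | CC(C)[C@@H]1CC[C@]2(C)C(=O)CCC(=C)[C@]2(O)C1 | intermediate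
9 | eudesma-4(15),5-dien-1-one | CC(C)[C@@H]1CC[C@]2(C)C(=O)CCC(=C)C2=C1 | intermediate
10 | 4β,15-dihydroxyeudesm-5-en-1-one | CC(C)[C@@H]1CC[C@]2(C)C(=O)CC[C@@](O)(CO)C2=C1 | intermediate
11 | 15-(tert-butyldimethylsilyloxy)-4β-hydroxyeudesm-5-en-1-one | CC(C)[C@@H]1CC[C@]2(C)C(=O)CC[C@@](O)(CO[Si](C)(C)C(C)(C)C)C2=C1 | intermediate
12 | 15-(tert-butyldimethylsilyloxy)-4β-(dimethylsilyloxy)eudesm-5-en-1-one | CC(C)[C@@H]1CC[C@]2(C)C(=O)CC[C@@](O[SiH](C)C)(CO[Si](C)(C)C(C)(C)C)C2=C1 | intermediate
13 | 15-(tert-butyldimethylsilyloxy)-4β,6β-[oxy(dimethylsilanediyl)]-5βH-eudesman-1-one | CC(C)[C@@H]1CC[C@@]2(C)[C@@H]3[C@@H]1[Si](C)(C)O[C@@]3(CO[Si](C)(C)C(C)(C)C)CCC2=O | intermediate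
14 | 15-(tert-butyldimethylsilyloxy)-4β,6β-dihydroxy-5βH-eudesman-1-one | CC(C)[C@@H]1CC[C@@]2(C)[C@H]([C@@H]1O)[C@](O)(CO[Si](C)(C)C(C)(C)C)CCC2=O | intermediate
15 | 4β,6β,15-trihydroxy-5βH-eudesman-1-one | CC(C)[C@@H]1CC[C@@]2(C)[C@H]([C@@H]1O)[C@](O)(CO)CCC2=O | intermediate
16 | (E)-cinnamonitrile | N#C/C=C/c1ccccc1 | starting material
17 | methyl (E)-cinnamimidate hydrochloride | COC(=N)/C=C/c1ccccc1.Cl | intermediate
18 | trimethyl (E)-orthocinnamate | COC(OC)(OC)/C=C/c1ccccc1 | intermediate
19 | 1-oxo 4,6,15-[(E)-orthocinnamate] | CC(C)[C@@H]1CC[C@@]2(C)[C@@H]3[C@@H]1O[C@]1(/C=C/c4ccccc4)OC[C@@]3(CCC2=O)O1 | intermediate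
20 | CNP0190302.1 | CC(C)[C@@H]1CC[C@@]2(C)[C@@H]3[C@@H]1O[C@]1(/C=C/c4ccccc4)OC[C@@]3(CC[C@@H]2O)O1 | target

Total step count: 15. Longest linear sequence: 13 steps (1 to 20 through steps 1, 3–12, 14 and 15).

Steps most likely to fail

Step 10. Three things may go wrong.
- Insertion of the doubly flanked trisubstituted alkene may be too slow.
- The alkylplatinum intermediate may lose H7 by β-hydride elimination, which moves the alkene toward C7 and erases that centre.
- Delivery may leak to the α face.

The fallback drops the tether and sets out from 11. Excess BH3·THF followed by NaOH/H2O2 is a hydroboration–oxidation, the reaction that adds H and OH to steroidal 5-enes anti to the angular methyl group. It should reduce the C1 ketone by axial attack and add H5 and O6 to the β face, giving 15-(tert-butyldimethylsilyloxy)-5βH-eudesmane-1α,4β,6β-triol F1. Bu4NF in THF then gives 5βH-eudesmane-1α,4β,6β,15-tetraol F2. Orthoester exchange with 18 under the conditions of step 14 follows, in which the remote equatorial O1 cannot join the cage. This comes back to the route at 20.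

Step 4. The 6-exo closure onto an unactivated alkyne may be outrun by further reduction and protonation of the ketyl, or by retro-aldol cleavage of the samarium alkoxide. The fallback replaces the radical closure by a Heck reaction and sets out from 2.
- The reductive aldol of step 3, run with commercial pent-4-enal, should give (2R,5R)-2-[(1R)-1-hydroxypent-4-en-1-yl]-2-methyl-5-(propan-2-yl)cyclohexan-1-one F3.
- Et3SiOTf and 2,6-lutidine give its triethylsilyl ether F4.
- KN(SiMe3)2 and N-(5-chloropyridin-2-yl)bis(trifluoromethanesulfonimide) give the C5(OTf)=C6 enol triflate F5. C6 is the only enolisable position.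
- Pd(OAc)2, PPh3 and Et3N in MeCN effect a 6-exo-trig intramolecular Heck reaction that forms C4–C5, followed by β-hydride loss of H4. This gives 1β-(triethylsilyloxy)eudesma-4(15),5-diene F6.
- Bu4NF gives eudesma-4(15),5-dien-1β-ol F7.
- Dess–Martin oxidation comes back to the route at 9.

Step 7. Osmylation may lose its preference for C4=C15 over C5=C6, or the s-cis diene may dimerise or isomerise before it reacts. The fallback reverses the order of oxidation and dehydration and sets out from 8, in which C4=C15 is the only alkene.
- OsO4/NMO, attacking equatorially and anti to the axial C14, should give 4β,5α,15-trihydroxyeudesman-1-one F8.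
- 2,2-Dimethoxypropane and PPTS give the 4β,15-O-isopropylidene derivative F9.
- Ph2S[OC(CF3)2Ph]2 dehydrates the remaining tertiary C5–OH toward C6, the only side with hydrogen, to give 4β,15-(isopropylidenedioxy)eudesm-5-en-1-one F10.
- Mild aqueous acetic acid comes back to the route at 10.

Further compounds
F1 | step 10 | 15-(tert-butyldimethylsilyloxy)-5βH-eudesmane-1α,4β,6β-triol | CC(C)[C@@H]1CC[C@@]2(C)[C@H]([C@@H]1O)[C@](O)(CO[Si](C)(C)C(C)(C)C)CC[C@@H]2O
F2 | step 10 | 5βH-eudesmane-1α,4β,6β,15-tetraol | CC(C)[C@@H]1CC[C@@]2(C)[C@H]([C@@H]1O)[C@](O)(CO)CC[C@@H]2O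
F3 | step 4 | (2R,5R)-2-[(1R)-1-hydroxypent-4-en-1-yl]-2-methyl-5-(propan-2-yl)cyclohexan-1-one | CC(C)[C@@H]1CC[C@](C)([C@H](O)CCC=C)C(=O)C1
F4 | step 4 | triethylsilyl ether of F3 | CC(C)[C@@H]1CC[C@](C)([C@H](O[Si](CC)(CC)CC)CCC=C)C(=O)C1
F5 | step 4 | C5(OTf)=C6 enol triflate of F4 | CC(C)[C@@H]1CC[C@](C)([C@H](O[Si](CC)(CC)CC)CCC=C)C(OS(=O)(=O)C(F)(F)F)=C1
F6 | step 4 | 1β-(triethylsilyloxy)eudesma-4(15),5-diene | CC(C)[C@@H]1CC[C@]2(C)[C@H](O[Si](CC)(CC)CC)CCC(=C)C2=C1
F7 | step 4 | eudesma-4(15),5-dien-1β-ol | CC(C)[C@@H]1CC[C@]2(C)[C@H](O)CCC(=C)C2=C1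
F8 | step 7 | 4β,5α,15-trihydroxyeudesman-1-one | CC(C)[C@@H]1CC[C@]2(C)C(=O)CC[C@@](O)(CO)[C@]2(O)C1
F9 | step 7 | 5α-hydroxy-4β,15-(isopropylidenedioxy)eudesman-1-one | CC(C)[C@@H]1CC[C@]2(C)C(=O)CC[C@@]3(COC(C)(C)O3)[C@]2(O)C1
F10 | step 7 | 4β,15-(isopropylidenedioxy)eudesm-5-en-1-one | CC(C)[C@@H]1CC[C@]2(C)C(=O)CC[C@@]3(COC(C)(C)O3)C2=C1
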